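**Plan**

- Retrosynthesis: the ring B–C2 bond is cut first (aryl taken off a chromone). Ring C is then unpicked carbon by carbon (C2, C3, C4) down to a ring A phenol. Last, the side chain is cut at C1''–C2'' and C3''–CH3 in one operation, leaving a benzylic chloride, a terminal alkyne and trimethylaluminium.
- Enabling feature: the E-trisubstituted C2''=C3'' alkene carries its methyl on C3'' and is joined to ring A only through benzylic C1''. This is the pattern left by syn-methylmetalation of a terminal alkyne followed by benzylation of the metal-bearing carbon.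
- Forward: the ring A chloride (from 2,4,6-trihydroxybenzaldehyde) and the silyloxy enyne (from pent-4-ynoic acid) are joined in the chain-forming step, with no ring closed. The para pivalate is then removed, the freed phenol directs ortho-formylation, the aldehyde is taken to the methyl ketone, ring C is closed as a chromone through O1–C2, and ring B is added last.
- Stereochemistry: C6'' (R) comes from oxazaborolidine-catalysed reduction of an isopropenyl ketone. The 2''E geometry comes from syn-carboalumination and retentive coupling. C2 (S) comes from rhodium-catalysed asymmetric 1,4-arylation of the chromone.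

Key step: step 9

**Remarks on the chemistry**

- The enyne that the carbon count of the side chain requires has a seven-carbon chain, a 2-methylhept-1-en-6-yne. Its C7 and C6 become C2'' and C3''.
- Assumption for step 17: the sense of induction is taken from rhodium/biaryl-diphosphine additions to cyclohexenone, where the (S)-ligand delivers aryl to the face that corresponds to the Re face of C2 of the chromone. Should the sense be opposite, the (R)-ligand is used with no other change.
- Compounds 1, 7, 10 (THF solution), 15 and 25 are commercial. Any minor enantiomer from step 7 would surface as a diastereomer after step 17 and is to be removed at 30 or 31.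

**Ring A fragment**

Step 1
Reactants: 1 2,4,6-trihydroxybenzaldehyde
Product: 2 4-formyl-3,5-dihydroxyphenyl pivalate
Conditions: PivCl (1.0 equiv), Et3N (1.05 equiv), THF, −20 → 0 °C
Reagents that add atoms: pivaloyl chloride, CC(C)(C)C(=O)Cl
Why: Selective mono-O-acylation (esterification), because the 4-hydroxyl is para to the formyl group, is the most acidic and least hindered phenol and is not tied up in the chelate with the carbonyl that shields the two ortho hydroxyls, so one equivalent of the bulky acyl chloride at low temperature should take it first.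

Step 2
Reactants: 2 4-formyl-3,5-dihydroxyphenyl pivalate
Product: 3 4-formyl-3,5-bis(methoxymethoxy)phenyl pivalate
Conditions: MOMCl (3 equiv), i-Pr2NEt (4 equiv), CH2Cl2, 0 °C → rt
Reagents that add atoms: chloromethyl methyl ether, COCCl
Why: O-Alkylation of the two remaining, equivalent ortho phenols as MOM acetals under amine base (Williamson-type etherification), conditions that leave the aryl pivalate and the aldehyde untouched.

Step 3
Reactants: 3 4-formyl-3,5-bis(methoxymethoxy)phenyl pivalate
Product: 4 4-(hydroxymethyl)-3,5-bis(methoxymethoxy)phenyl pivalate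
Conditions: NaBH4, THF/EtOH, 0 °C
Reagents that add atoms: none
Why: Borohydride reduction of the aldehyde, which at 0 °C is far faster than any attack on the hindered aryl pivalate.

Step 4
Reactants: 4 4-(hydroxymethyl)-3,5-bis(methoxymethoxy)phenyl pivalate
Product: 6 4-(chloromethyl)-3,5-bis(methoxymethoxy)phenyl pivalate, via benzylic mesylate 5 (not isolated)
Conditions: MsCl, Et3N, LiCl, THF, 0 °C → rt; used promptly after filtration through a short pad of basic alumina
Reagents that add atoms: lithium chloride, [Li+].[Cl-]; methanesulfonyl chloride, CS(=O)(=O)Cl (its atoms stay only in intermediate 5)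
Why: Mesylation and in situ chloride displacement at an activated benzylic carbon (SN2) under basic conditions that spare the MOM acetals, the para acyloxy group lowering the tendency of the bis-ortho-alkoxy benzylic chloride to ionise.

**Enyne fragment**

Step 5
Reactants: 7 pent-4-ynoic acid
Product: 9 N-methoxy-N-methylpent-4-ynamide, via acyl imidazole 8 (not isolated)
Conditions: 1,1'-carbonyldiimidazole, CH2Cl2, rt; then MeNH(OMe)·HCl, rt
Reagents that add atoms: N,O-dimethylhydroxylamine hydrochloride, CNOC.Cl; 1,1'-carbonyldiimidazole, O=C(n1ccnc1)n1ccnc1 (its atoms stay only in intermediate 8)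
Why: Amide formation through the acyl imidazole (carbonyldiimidazole activation) gives the Weinreb amide, and neither reagent touches the terminal alkyne.

Step 6
Reactants: 9 N-methoxy-N-methylpent-4-ynamide; 10 isopropenylmagnesium bromide
Product: 12 2-methylhept-1-en-6-yn-3-one, via tetrahedral magnesium adduct 11 (not isolated)
Conditions: 10 (1.5 equiv, THF solution), THF, −20 → 0 °C; inverse quench into cold 1 M aq HCl
Reagents that add atoms: isopropenylmagnesium bromide 10, C=C(C)[Mg]Br
Why: Weinreb ketone synthesis, in which the chelated tetrahedral adduct 11 blocks over-addition and collapses to the enone only on the acidic quench, which also keeps the released hydroxylamine protonated so that it does not add to the enone.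

Step 7
Reactants: 12 2-methylhept-1-en-6-yn-3-one
Product: 13 (3R)-2-methylhept-1-en-6-yn-3-ol
Conditions: (S)-2-methyl-CBS-oxazaborolidine ((S)-1-methyl-3,3-diphenyltetrahydro-1H,3H-pyrrolo[1,2-c][1,3,2]oxazaborole, 0.2 equiv), catecholborane (1.5 equiv), toluene, −78 °C; MeOH, then aq NaOH wash
Reagents that add atoms: none
Why: Corey–Bakshi–Shibata reduction, in which the ketone binds the catalyst boron with the branched isopropenyl group as the large substituent, so the (S)-catalyst should deliver hydride to the Si face and set C3 as R, while catecholborane at −78 °C does not hydroborate the alkyne or the alkene.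

Step 8
Reactants: 13 (3R)-2-methylhept-1-en-6-yn-3-ol
Product: 14 (3R)-3-(tert-butyldimethylsilyloxy)-2-methylhept-1-en-6-yne
Conditions: TBSCl, imidazole, DMF, rt
Reagents that add atoms: tert-butyldimethylsilyl chloride, CC(C)(C)[Si](C)(C)Cl
Why: Imidazole-promoted silylation of the secondary allylic alcohol gives an ether that is inert to organoaluminium reagents and does not disturb the stereocentre.

**Chain-forming step**

Step 9
Reactants: 14 (3R)-3-(tert-butyldimethylsilyloxy)-2-methylhept-1-en-6-yne; 15 trimethylaluminium; 6 4-(chloromethyl)-3,5-bis(methoxymethoxy)phenyl pivalate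
Product: 17 4-[(2E,6R)-6-(tert-butyldimethylsilyloxy)-3,7-dimethylocta-2,7-dienyl]-3,5-bis(methoxymethoxy)phenyl pivalate, via alkenylalane 16 (not isolated)
Conditions: Me3Al (2.0 equiv), Cp2ZrCl2 (0.25 equiv), CH2Cl2, 0 °C → rt; volatiles removed in vacuo; then 6 (0.8 equiv), Pd(PPh3)4 (5 mol %), THF, rt
Reagents that add atoms: trimethylaluminium 15, C[Al](C)C
Why: Zirconium-catalysed methylalumination of a terminal alkyne (Negishi carboalumination) followed by palladium-catalysed coupling of the alkenylalane with a benzylic halide, the sequence known from polyprenylated arene and quinone side chains, is the closest known reaction type and is used here without change. The zirconocene–Me3Al species adds methyl and aluminium syn across the triple bond, methyl to the internal carbon (C3'') and aluminium to the terminal carbon (C2''), which should give (E)-alkenylalane 16 with C4'' trans to the metal. Zerovalent palladium inserts into the benzylic C–Cl bond of 6, the alkenyl group passes from aluminium to palladium with retention, and reductive elimination forms C1''–C2'' with the E geometry intact. No ring is closed and no stereocentre is made; the (R)-silyloxy centre is a spectator. The step needs regio- and syn-selective methylmetalation and reaction of the alkyne in preference to the alkene, and both are secured by the terminal alkyne, which is far more reactive than the 1,1-disubstituted alkene next to the silyl ether under achiral Cp2ZrCl2. The para pivalate tempers ionisation of the bis-ortho-alkoxy benzylic chloride, and removal of excess Me3Al with a switch to THF keeps the aluminium species from attacking the ester or the MOM acetals.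

**Ring C**

Step 10
Reactants: 17 4-[(2E,6R)-6-(tert-butyldimethylsilyloxy)-3,7-dimethylocta-2,7-dienyl]-3,5-bis(methoxymethoxy)phenyl pivalate
Product: 18 4-[(2E,6R)-6-(tert-butyldimethylsilyloxy)-3,7-dimethylocta-2,7-dienyl]-3,5-bis(methoxymethoxy)phenol
Conditions: K2CO3, MeOH, rt
Reagents that add atoms: none
Why: Base-catalysed methanolysis (transesterification) of the aryl ester frees only the oxygen that is to become O1, while the alkyl silyl ether and the MOM acetals are stable to carbonate in methanol.

Step 11
Reactants: 18 4-[(2E,6R)-6-(tert-butyldimethylsilyloxy)-3,7-dimethylocta-2,7-dienyl]-3,5-bis(methoxymethoxy)phenol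
Product: 20 3-[(2E,6R)-6-(tert-butyldimethylsilyloxy)-3,7-dimethylocta-2,7-dienyl]-6-hydroxy-2,4-bis(methoxymethoxy)benzaldehyde, via hydroxymethylphenol 19 (not isolated)
Conditions: MgCl2 (anhydrous, 2 equiv), Et3N (4 equiv), (CH2O)n (6 equiv), THF, reflux; aq NH4Cl work-up
Reagents that add atoms: paraformaldehyde (as formaldehyde), C=O
Why: Magnesium-mediated ortho-formylation of a phenol (Casnati–Skattebøl reaction), in which the magnesium phenoxide delivers formaldehyde to the ortho carbon through a six-membered chelate and a second formaldehyde oxidises hydroxymethylphenol 19 by hydride transfer; the two ortho positions are equivalent and the para position is blocked, so one aldehyde is expected under non-acidic conditions that spare the acetals, the silyl ether and the alkenes.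

Step 12
Reactants: 20 3-[(2E,6R)-6-(tert-butyldimethylsilyloxy)-3,7-dimethylocta-2,7-dienyl]-6-hydroxy-2,4-bis(methoxymethoxy)benzaldehyde
Product: 21 4-[(2E,6R)-6-(tert-butyldimethylsilyloxy)-3,7-dimethylocta-2,7-dienyl]-2-(1-hydroxyethyl)-3,5-bis(methoxymethoxy)phenol (both epimers at the new carbinol carbon)
Conditions: MeMgBr (3 equiv), THF, −78 → 0 °C; aq NH4Cl; crude product used directly
Reagents that add atoms: methylmagnesium bromide, C[Mg]Br
Why: Grignard 1,2-addition to the aldehyde after deprotonation of the phenol by the first equivalent brings in the carbon that becomes C3, and the new carbinol centre is left uncontrolled because the next step removes it.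

Step 13
Reactants: 21 4-[(2E,6R)-6-(tert-butyldimethylsilyloxy)-3,7-dimethylocta-2,7-dienyl]-2-(1-hydroxyethyl)-3,5-bis(methoxymethoxy)phenol
Product: 22 1-{3-[(2E,6R)-6-(tert-butyldimethylsilyloxy)-3,7-dimethylocta-2,7-dienyl]-6-hydroxy-2,4-bis(methoxymethoxy)phenyl}ethanone
Conditions: MnO2 (activated, excess), CH2Cl2, rt
Reagents that add atoms: none
Why: Oxidation of a benzylic alcohol with activated MnO2 is selective for the benzylic carbinol, leaves the silyl ether, the acetals and both alkenes alone, and gives a ketone stabilised by the hydrogen bond to the ortho phenol.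

Step 14
Reactants: 22 1-{3-[(2E,6R)-6-(tert-butyldimethylsilyloxy)-3,7-dimethylocta-2,7-dienyl]-6-hydroxy-2,4-bis(methoxymethoxy)phenyl}ethanone
Product: 24 6-[(2E,6R)-6-(tert-butyldimethylsilyloxy)-3,7-dimethylocta-2,7-dienyl]-5,7-bis(methoxymethoxy)-4H-chromen-4-one, via enaminone 23 (not isolated)
Conditions: Me2NCH(OMe)2 (3 equiv), toluene, 90 °C; concentrate; then AcOH, CH2Cl2, 40 °C
Reagents that add atoms: N,N-dimethylformamide dimethyl acetal, COC(OC)N(C)C
Why: Condensation of the methyl ketone with the formamide acetal gives enaminone 23, and mild acid then promotes conjugate addition of the ortho phenol with loss of dimethylamine (enaminone route to chromones, 6-endo closure through O1–C2); only the oxygen freed from the pivalate can close the ring, so the side chain ends at C6.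

**Ring B and end game**

Step 15
Reactants: 25 4-bromo-2-methoxyphenol
Product: 26 4-bromo-2-methoxy-1-(methoxymethoxy)benzene
Conditions: MOMCl, i-Pr2NEt, CH2Cl2, 0 °C → rt
Reagents that add atoms: chloromethyl methyl ether, COCCl
Why: O-Alkylation of the phenol as its MOM acetal (Williamson-type etherification) gives a group that survives organolithium chemistry and falls off with the other acetals at the end.

Step 16
Reactants: 26 4-bromo-2-methoxy-1-(methoxymethoxy)benzene
Product: 29 [3-methoxy-4-(methoxymethoxy)phenyl]boronic acid, via aryllithium 27 (not isolated), via lithium borate 28 (not isolated)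
Conditions: n-BuLi, THF, −78 °C; B(Oi-Pr)3, −78 °C → rt; aq NH4Cl
Reagents that add atoms: triisopropyl borate, CC(C)OB(OC(C)C)OC(C)C; water, O; n-butyllithium, [Li]CCCC (its lithium stays only in intermediates 27 and 28)
Why: Bromine–lithium exchange followed by borylation of the aryllithium and mild hydrolysis of the borate is the standard route to arylboronic acids, and the near-neutral work-up keeps the MOM acetal.

Step 17
Reactants: 24 6-[(2E,6R)-6-(tert-butyldimethylsilyloxy)-3,7-dimethylocta-2,7-dienyl]-5,7-bis(methoxymethoxy)-4H-chromen-4-one; 29 [3-methoxy-4-(methoxymethoxy)phenyl]boronic acid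
Product: 30 (2S)-6-[(2E,6R)-6-(tert-butyldimethylsilyloxy)-3,7-dimethylocta-2,7-dienyl]-2-[3-methoxy-4-(methoxymethoxy)phenyl]-5,7-bis(methoxymethoxy)-2,3-dihydro-4H-chromen-4-one
Conditions: 29 (2.5 equiv), [RhCl(C2H4)2]2 (2.5 mol %), (S)-2,2'-bis[bis(3,4,5-trifluorophenyl)phosphino]-6,6'-dimethoxy-1,1'-biphenyl ((S)-MeO-F12-BIPHEP, 5.5 mol %), aq KOH (10 mol %), CH2Cl2/H2O, 30 °C
Reagents that add atoms: none
Why: Rhodium-catalysed asymmetric 1,4-addition of an arylboronic acid to an enone (Hayashi–Miyaura reaction), a known route from chromones to flavanones, in which the aryl group passes from boron to monovalent rhodium, the C2=C3 bond inserts with aryl delivered to the Re face of C2 under control of the axially chiral diphosphine (setting C2 as S) and water protonates the rhodium enolate, while the electron-poor ligand and the flanking 5-alkoxy group disfavour 1,2-addition and the isolated side-chain alkenes do not insert.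

Step 18
Reactants: 30 (2S)-6-[(2E,6R)-6-(tert-butyldimethylsilyloxy)-3,7-dimethylocta-2,7-dienyl]-2-[3-methoxy-4-(methoxymethoxy)phenyl]-5,7-bis(methoxymethoxy)-2,3-dihydro-4H-chromen-4-one
Product: 31 (2S)-5,7-dihydroxy-2-(4-hydroxy-3-methoxyphenyl)-6-[(2E,6R)-6-hydroxy-3,7-dimethylocta-2,7-dienyl]-2,3-dihydro-4H-chromen-4-one
Conditions: HCl (about 1 M in MeOH), rt → 40 °C, monitored and stopped at full conversion
Reagents that add atoms: none
Why: Acid-catalysed acetal exchange of the three MOM ethers and methanolysis of the silyl ether (global deprotection) under mild conditions that should not open or epimerise the flavanone at C2, ionise the allylic alcohol or cyclise the freed phenols onto the C2''=C3'' alkene.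

**Compound list**

1 | 2,4,6-trihydroxybenzaldehyde | O=Cc1c(O)cc(O)cc1O | starting material
2 | 4-formyl-3,5-dihydroxyphenyl pivalate | CC(C)(C)C(=O)Oc1cc(O)c(C=O)c(O)c1 | intermediate
3 | 4-formyl-3,5-bis(methoxymethoxy)phenyl pivalate | CC(C)(C)C(=O)Oc1cc(OCOC)c(C=O)c(OCOC)c1 | intermediate
4 | 4-(hydroxymethyl)-3,5-bis(methoxymethoxy)phenyl pivalate | CC(C)(C)C(=O)Oc1cc(OCOC)c(CO)c(OCOC)c1 | intermediate
5 | 4-[(methylsulfonyloxy)methyl]-3,5-bis(methoxymethoxy)phenyl pivalate | CC(C)(C)C(=O)Oc1cc(OCOC)c(COS(C)(=O)=O)c(OCOC)c1 | intermediate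
6 | 4-(chloromethyl)-3,5-bis(methoxymethoxy)phenyl pivalate | CC(C)(C)C(=O)Oc1cc(OCOC)c(CCl)c(OCOC)c1 | intermediate
7 | pent-4-ynoic acid | C#CCCC(=O)O | starting material
8 | 1-(1H-imidazol-1-yl)pent-4-yn-1-one | C#CCCC(=O)n1ccnc1 | intermediate
9 | N-methoxy-N-methylpent-4-ynamide | C#CCCC(=O)N(C)OC | intermediate
10 | isopropenylmagnesium bromide (prop-1-en-2-ylmagnesium bromide) | C=C(C)[Mg]Br | starting material
11 | bromomagnesium 3-[methoxy(methyl)amino]-2-methylhept-1-en-6-yn-3-olate | C=C(C)C(CCC#C)(O[Mg]Br)N(C)OC | intermediate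
12 | 2-methylhept-1-en-6-yn-3-one | C=C(C)C(=O)CCC#C | intermediate
13 | (3R)-2-methylhept-1-en-6-yn-3-ol | C=C(C)[C@H](O)CCC#C | intermediate
14 | (3R)-3-(tert-butyldimethylsilyloxy)-2-methylhept-1-en-6-yne | C=C(C)[C@H](O[Si](C)(C)C(C)(C)C)CCC#C | intermediate
15 | trimethylaluminium | C[Al](C)C | starting material
16 | [(1E,5R)-5-(tert-butyldimethylsilyloxy)-2,6-dimethylhepta-1,6-dienyl]dimethylalane | C=C(C)[C@H](O[Si](C)(C)C(C)(C)C)CC/C(C)=C/[Al](C)C | intermediate
17 | 4-[(2E,6R)-6-(tert-butyldimethylsilyloxy)-3,7-dimethylocta-2,7-dienyl]-3,5-bis(methoxymethoxy)phenyl pivalate | C=C(C)[C@H](O[Si](C)(C)C(C)(C)C)CC/C(C)=C/Cc1c(OCOC)cc(OC(=O)C(C)(C)C)cc1OCOC | intermediate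
18 | 4-[(2E,6R)-6-(tert-butyldimethylsilyloxy)-3,7-dimethylocta-2,7-dienyl]-3,5-bis(methoxymethoxy)phenol | C=C(C)[C@H](O[Si](C)(C)C(C)(C)C)CC/C(C)=C/Cc1c(OCOC)cc(O)cc1OCOC | intermediate
19 | 4-[(2E,6R)-6-(tert-butyldimethylsilyloxy)-3,7-dimethylocta-2,7-dienyl]-2-(hydroxymethyl)-3,5-bis(methoxymethoxy)phenol | C=C(C)[C@H](O[Si](C)(C)C(C)(C)C)CC/C(C)=C/Cc1c(OCOC)cc(O)c(CO)c1OCOC | intermediate
20 | 3-[(2E,6R)-6-(tert-butyldimethylsilyloxy)-3,7-dimethylocta-2,7-dienyl]-6-hydroxy-2,4-bis(methoxymethoxy)benzaldehyde | C=C(C)[C@H](O[Si](C)(C)C(C)(C)C)CC/C(C)=C/Cc1c(OCOC)cc(O)c(C=O)c1OCOC | intermediate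
21 | 4-[(2E,6R)-6-(tert-butyldimethylsilyloxy)-3,7-dimethylocta-2,7-dienyl]-2-(1-hydroxyethyl)-3,5-bis(methoxymethoxy)phenol (both carbinol epimers) | C=C(C)[C@H](O[Si](C)(C)C(C)(C)C)CC/C(C)=C/Cc1c(OCOC)cc(O)c(C(C)O)c1OCOC | intermediate
22 | 1-{3-[(2E,6R)-6-(tert-butyldimethylsilyloxy)-3,7-dimethylocta-2,7-dienyl]-6-hydroxy-2,4-bis(methoxymethoxy)phenyl}ethanone | C=C(C)[C@H](O[Si](C)(C)C(C)(C)C)CC/C(C)=C/Cc1c(OCOC)cc(O)c(C(C)=O)c1OCOC | intermediate
23 | (2E)-1-{3-[(2E,6R)-6-(tert-butyldimethylsilyloxy)-3,7-dimethylocta-2,7-dienyl]-6-hydroxy-2,4-bis(methoxymethoxy)phenyl}-3-(dimethylamino)prop-2-en-1-one | C=C(C)[C@H](O[Si](C)(C)C(C)(C)C)CC/C(C)=C/Cc1c(OCOC)cc(O)c(C(=O)/C=C/N(C)C)c1OCOC | intermediate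
24 | 6-[(2E,6R)-6-(tert-butyldimethylsilyloxy)-3,7-dimethylocta-2,7-dienyl]-5,7-bis(methoxymethoxy)-4H-chromen-4-one | C=C(C)[C@H](O[Si](C)(C)C(C)(C)C)CC/C(C)=C/Cc1c(OCOC)cc2occc(=O)c2c1OCOC | intermediate
25 | 4-bromo-2-methoxyphenol | COc1cc(Br)ccc1O | starting material
26 | 4-bromo-2-methoxy-1-(methoxymethoxy)benzene | COCOc1ccc(Br)cc1OC | intermediate
27 | [3-methoxy-4-(methoxymethoxy)phenyl]lithium | [Li]c1ccc(OCOC)c(OC)c1 | intermediate
28 | lithium [3-methoxy-4-(methoxymethoxy)phenyl]tri(propan-2-yloxy)borate | [Li+].COCOc1ccc([B-](OC(C)C)(OC(C)C)OC(C)C)cc1OC | intermediate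
29 | [3-methoxy-4-(methoxymethoxy)phenyl]boronic acid | COCOc1ccc(B(O)O)cc1OC | intermediate
30 | (2S)-6-[(2E,6R)-6-(tert-butyldimethylsilyloxy)-3,7-dimethylocta-2,7-dienyl]-2-[3-methoxy-4-(methoxymethoxy)phenyl]-5,7-bis(methoxymethoxy)-2,3-dihydro-4H-chromen-4-one | C=C(C)[C@H](O[Si](C)(C)C(C)(C)C)CC/C(C)=C/Cc1c(OCOC)cc2c(c1OCOC)C(=O)C[C@@H](c1ccc(OCOC)c(OC)c1)O2 | intermediate
31 | (2S)-5,7-dihydroxy-2-(4-hydroxy-3-methoxyphenyl)-6-[(2E,6R)-6-hydroxy-3,7-dimethylocta-2,7-dienyl]-2,3-dihydro-4H-chromen-4-one | C=C(C)[C@H](O)CC/C(C)=C/Cc1c(O)cc2c(c1O)C(=O)C[C@@H](c1ccc(O)c(OC)c1)O2 | target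

**Step count and risks**

Total: 18 steps. Longest linear sequence: 12 steps (steps 1–4, 9, 10–14, 17, 18 from 1; the same length through steps 5–8 from 7).

Steps most likely to fail:

1. Step 9. The electron-rich benzylic chloride may ionise and self-condense under the Lewis-acidic aluminium species, the alane may attack the aryl ester, or regiocontrol of the methylalumination may be incomplete. The fallback reverses the polarity of the sp2–sp3 coupling while making the same two bonds, and sets out from alkyne 14 and chloride 6. The carboalumination mixture holding alkenylalane 16 is quenched with iodine in THF at −30 °C to give, with retention, tert-butyl{[(3R,6E)-7-iodo-2,6-dimethylhepta-1,6-dien-3-yl]oxy}dimethylsilane F1. Chloride 6 is converted with zinc dust and LiCl in THF into {[2,6-bis(methoxymethoxy)-4-(pivaloyloxy)phenyl]methyl}zinc chloride F2, a reagent that tolerates the ester and the acetals. Negishi coupling of F1 with F2 under Pd(PPh3)4 in THF then comes back to the route at 17.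

2. Step 11. Over-hydroxymethylation, diarylmethane formation on the very electron-rich ring, or chelation-assisted loss of the MOM group next to the new carbonyl may spoil the formylation. The fallback puts in the acetyl group directly by directed ortho-metalation and sets out from phenol 18. Ethyl vinyl ether and pyridinium p-toluenesulfonate in CH2Cl2 give 1-(1-ethoxyethoxy)-4-[(2E,6R)-6-(tert-butyldimethylsilyloxy)-3,7-dimethylocta-2,7-dienyl]-3,5-bis(methoxymethoxy)benzene F3. n-BuLi in THF (−78 → −20 °C) removes a ring hydrogen flanked by two acetal oxygens (both such positions are equivalent) to give {3-[(2E,6R)-6-(tert-butyldimethylsilyloxy)-3,7-dimethylocta-2,7-dienyl]-6-(1-ethoxyethoxy)-2,4-bis(methoxymethoxy)phenyl}lithium F4. Acylation with N-methoxy-N-methylacetamide gives 1-{3-[(2E,6R)-6-(tert-butyldimethylsilyloxy)-3,7-dimethylocta-2,7-dienyl]-6-(1-ethoxyethoxy)-2,4-bis(methoxymethoxy)phenyl}ethanone F5. Pyridinium p-toluenesulfonate in MeOH at rt then removes the far more labile ethoxyethyl acetal and leaves the MOM groups, so the route is rejoined at 22 and steps 12 and 13 are bypassed.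

3. Step 17. The electron-rich, 5-alkoxylated chromone may be too poor an acceptor, protodeboronation of the boronic acid may outrun addition, or facial selectivity may be low. The fallback closes ring C by oxa-Michael addition instead and sets out from hydroxy ketone 22. Vanillin is protected (MOMCl, i-Pr2NEt, CH2Cl2) as 3-methoxy-4-(methoxymethoxy)benzaldehyde F6. Claisen–Schmidt condensation of 22 with F6 (KOH, EtOH, rt) gives (2E)-1-{3-[(2E,6R)-6-(tert-butyldimethylsilyloxy)-3,7-dimethylocta-2,7-dienyl]-6-hydroxy-2,4-bis(methoxymethoxy)phenyl}-3-[3-methoxy-4-(methoxymethoxy)phenyl]prop-2-en-1-one F7. NaOAc in refluxing EtOH closes it to the flavanone as a mixture of 30 and its C2 epimer, (2R)-6-[(2E,6R)-6-(tert-butyldimethylsilyloxy)-3,7-dimethylocta-2,7-dienyl]-2-[3-methoxy-4-(methoxymethoxy)phenyl]-5,7-bis(methoxymethoxy)-2,3-dihydro-4H-chromen-4-one F8. The two are separated by preparative HPLC on a chiral stationary phase, the unwanted epimer is returned to the equilibrium through the chalcone with base, and the route is rejoined at 30.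

**Further compounds**

F1 | step 9 | tert-butyl{[(3R,6E)-7-iodo-2,6-dimethylhepta-1,6-dien-3-yl]oxy}dimethylsilane | C=C(C)[C@H](O[Si](C)(C)C(C)(C)C)CC/C(C)=C/I
F2 | step 9 | {[2,6-bis(methoxymethoxy)-4-(pivaloyloxy)phenyl]methyl}zinc chloride | CC(C)(C)C(=O)Oc1cc(OCOC)c(C[Zn]Cl)c(OCOC)c1
F3 | step 11 | 1-(1-ethoxyethoxy)-4-[(2E,6R)-6-(tert-butyldimethylsilyloxy)-3,7-dimethylocta-2,7-dienyl]-3,5-bis(methoxymethoxy)benzene | C=C(C)[C@H](O[Si](C)(C)C(C)(C)C)CC/C(C)=C/Cc1c(OCOC)cc(OC(C)OCC)cc1OCOC
F4 | step 11 | {3-[(2E,6R)-6-(tert-butyldimethylsilyloxy)-3,7-dimethylocta-2,7-dienyl]-6-(1-ethoxyethoxy)-2,4-bis(methoxymethoxy)phenyl}lithium | C=C(C)[C@H](O[Si](C)(C)C(C)(C)C)CC/C(C)=C/Cc1c(OCOC)cc(OC(C)OCC)c([Li])c1OCOC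
F5 | step 11 | 1-{3-[(2E,6R)-6-(tert-butyldimethylsilyloxy)-3,7-dimethylocta-2,7-dienyl]-6-(1-ethoxyethoxy)-2,4-bis(methoxymethoxy)phenyl}ethanone | C=C(C)[C@H](O[Si](C)(C)C(C)(C)C)CC/C(C)=C/Cc1c(OCOC)cc(OC(C)OCC)c(C(C)=O)c1OCOC
F6 | step 17 | 3-methoxy-4-(methoxymethoxy)benzaldehyde | COCOc1ccc(C=O)cc1OC
F7 | step 17 | (2E)-1-{3-[(2E,6R)-6-(tert-butyldimethylsilyloxy)-3,7-dimethylocta-2,7-dienyl]-6-hydroxy-2,4-bis(methoxymethoxy)phenyl}-3-[3-methoxy-4-(methoxymethoxy)phenyl]prop-2-en-1-one | C=C(C)[C@H](O[Si](C)(C)C(C)(C)C)CC/C(C)=C/Cc1c(OCOC)cc(O)c(C(=O)/C=C/c2ccc(OCOC)c(OC)c2)c1OCOC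
F8 | step 17 | (2R)-6-[(2E,6R)-6-(tert-butyldimethylsilyloxy)-3,7-dimethylocta-2,7-dienyl]-2-[3-methoxy-4-(methoxymethoxy)phenyl]-5,7-bis(methoxymethoxy)-2,3-dihydro-4H-chromen-4-one | C=C(C)[C@H](O[Si](C)(C)C(C)(C)C)CC/C(C)=C/Cc1c(OCOC)cc2c(c1OCOC)C(=O)C[C@H](c1ccc(OCOC)c(OC)c1)O2
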